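## Structural features

1. Labels used throughout for target 19:
   - γ-lactone ring D = C1(=O)–O2–C3(CH3)–C3a–C9a
   - cyclohexene ring B = C3a–C4–C4a–C8a(OH)–C9=C9a
   - cyclohexane ring A = C4a–C5–C6–C7–C8–C8a
   - cyclopentane ring C = C3–C3a–C4–C10–C11
   - the N-acetylpiperidine (N1′, C2′–C6′, 6′-CH3) hangs on C11 through the single bond C11–C2′
2. Rings B, C and D all share the methine C3a and form a bowl. H-3a, H-4, H-11, the 3-methyl group and the 8a-hydroxyl lie on its convex (α) face, while H-4a and the piperidine lie on the concave (β) face, so the four non-hydrogen substituents of ring C (C2′, O2, C9a, C4a) are all cis.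
3. Six of the eight stereocentres are contiguous (C11, C3, C3a, C4, C4a, C8a; C3 and C8a are fully substituted carbinol carbons). Rings A/B are trans-fused, and the cis pair C2′/C6′ communicates with the core only across a rotatable bond.
4. The fragile groups are the tertiary allylic γ-hydroxy-α,β-unsaturated lactone (reducible, prone to dehydration toward an arene), the tertiary C3–O2 bond (ionisation, β-elimination) and any 1,4-cyclohexadiene precursor of ring B (aromatisation).
5. The real difficulty is the all-cis ring C, with its quaternary carbinol C3 and the heterocycle on the concave face, together with the C11/C2′ attached-ring relationship.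
6. The key step exploits this feature: in ring C the chain C4–C3a–C3(O)(CH3) is the β-carbon, α-carbon and carbonyl carbon of an acetyl group on ring B, and C10–C11(hetaryl) is a terminal 2-pyridylacetylene. Ring C is therefore a reductive [3+2] adduct that joins two electrophilic carbons (C4 and C10), and the C3 alkoxide it creates sits 1,4 to C1 and closes ring D.
7. The C10=C11 double bond left by that step lets H-11 be delivered last from the convex face, which is what places the heterocycle on the concave face.

## Logic of the disconnections

**19 ⇒ 16.**
- Bond cut: the C9=C9a π bond is removed (H added at C9 and C9a).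
- Reason: the enoate is the one group that cannot be trusted to survive reduction of a pyridine.
- Gain: the nitrogen ring can be made with no chemoselectivity constraint.
- Demand: enolisation at C9a in the presence of the acetamide and the free 8a-OH, and elimination toward C9 rather than C3a.

**16 ⇒ 15.**
- Bond cut: the N1′–C(=O) bond.
- Reason: the acetyl group is put on after the reduction because N-acylation of a 2,6-disubstituted pyridine is not available as an activating device.
- Gain: none in skeleton.
- Demand: N- over O-selectivity against a tertiary alcohol.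

**15 ⇒ 14.**
- Bonds cut: ten X–H bonds (C10, C11, C9, C9a, C2′–C6′, N1′).
- Gain: three stereocentres (C11, C2′, C6′) vanish and the piperidine becomes a flat, robust hetarene.
- Demand: H2 must reach C10=C11 from the α face, and one face of the pyridinium ring must be presented to the catalyst.

**14 ⇒ 12.**
- Bond cut: the C8a–O bond, with allylic transposition (C9=C9a back to C8a=C9, H back on C9a).
- Reason: C8a is γ to C1, a dissonant position best oxidised from a β,γ-unsaturated lactone.
- Gain: one quaternary stereocentre less.
- Demand: oxygen delivery to C8a only, from the α face.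

**12 ⇒ 8 + 9 (key).**
- Bonds cut: C4–C10, C11–C3 and O2–C1.
- Reason: these three bonds hold rings C and D and the whole hetaryl unit. Cutting them removes two rings and three stereocentres (C4, C3a, C3) and leaves a bicyclic enone and a commercial alkyne.
- Demand: a reductive union of C4 with C10, metal on C11, attack on the β face of 8, closure onto the ketone faster than protonolysis, and epimerisation at C9a before lactonisation.

**8 ⇒ 6 + 7.**
- Bonds cut: C3a–C9a and C4–C4a of ring B ([4+2]).
- Gain: ring B and the only independent stereocentre (C4a) arise in one step from a monocyclic diene.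
- Demand: "ortho" regiochemistry, and facial control by the acyl substituent of 6, which is later the leaving group of the lactonisation.

**6 ⇒ 3 + 4, and 3 ⇒ 1 + 2.**
- Bonds cut: the N–C1 bond and the C9=C9a bond (numbering of 19).
- Gain: all material is commercial.
- Demand: E geometry.

## Other disconnections considered

**Alternative 1:** this is the first that comes to mind.
- Cut: C3a–C9a and C4–C4a of ring B, with O2–C1 kept as a tether.
- Forward step: thermal ester-tethered intramolecular Diels–Alder reaction of the tertiary cyclopentenyl dienoate A1 to the tetracycle A2, followed by oxidation at C8a and reduction of the pyridine.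
- Grounds for preferring the chosen plan:
  - Ring C with C3 and C11 must be built and resolved beforehand through a configurationally labile α-hetaryl ketone.
  - A hindered tertiary allylic alcohol must be acylated.
  - The unactivated cyclopentene needs temperatures at which a tertiary allylic ester ionises or eliminates.
  - The chosen plan makes ring C, ring D and the C–hetaryl connection in one operation and needs no preformed cyclopentane.

**Alternative 2:**
- Cut: C11–C2′ last.
- Forward steps: iodolactonisation of the tricyclic diene acid A3 to the iodolactone A4, then nickel-catalysed reductive cross-electrophile coupling with the bromopyridine A5 to give A2.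
- Grounds for preferring the chosen plan:
  - The C11 radical is planar and its convex α face is the open one, so the intrinsic preference puts the hetaryl group on the wrong face and must be overridden by the catalyst.
  - The halolactonisation must distinguish two trisubstituted alkenes.
  - A3 itself needs its own multistep synthesis.
  - In the chosen plan C11 is set by the intrinsic preference (H from the convex face).

**Alternative 3:**
- Cut: C2′–C11 and O2–C3 together, using the 1,3-amino alcohol retron N1′–C2′–C11–C3–O2.
- Forward step: 1,3-dipolar cycloaddition of the cyclic nitrone A6 to the C3=C11 double bond of A3 to give the isoxazolidine A7, then N–O cleavage and lactonisation.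
- Merit: the syn addition gives the cis O2/C2′ relationship.
- Grounds for preferring the chosen plan, three intrinsic preferences oppose the target:
  - The dipole must approach the concave β face.
  - The C11/C2′ relationship requires the endo transition state, with ring C under the piperidine ring.
  - Attack anti to the 6′-methyl group leads to a trans-2′,6′ piperidine.

Key step: step 4

Assumption: the (2R)-sultam is taken to expose the Cα-Re face of the s-cis, C=O/SO2-anti dienoyl conformer, as in other uncatalysed cycloadditions of N-enoyl bornanesultams. If the sense were opposite, the equally available antipode would be used with no other change.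

## Route

Step 1
Reactants: 1 cyclohex-1-ene-1-carbaldehyde; 2 malonic acid
Product: 3 (2E)-3-(cyclohex-1-en-1-yl)prop-2-enoic acid
Conditions: pyridine, piperidine (cat.), 95 °C
Reagents that add atoms: none
Why: Doebner–Knoevenagel condensation with decarboxylation should give the thermodynamically preferred (E)-dienoic acid; no stereocentre is formed.

Step 2
Reactants: 3 (2E)-3-(cyclohex-1-en-1-yl)prop-2-enoic acid; 4 (2R)-bornane-10,2-sultam
Product: 6 N-[(2E)-3-(cyclohex-1-en-1-yl)prop-2-enoyl]-(2R)-bornane-10,2-sultam, via mixed pivalic anhydride 5 (not isolated)
Conditions: PivCl, Et3N, THF, −20 °C; then 4, LiCl, DMAP (cat.), 0 °C to rt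
Reagents that add atoms: none
Why: N-acylation of the sulfonamide nitrogen through a mixed anhydride, which is attacked at the dienoyl carbonyl group because the pivaloyl carbonyl is shielded. The auxiliary leaves again in step 4, so it needs no separate removal step.

Step 3
Reactants: 6 N-dienoyl sultam; 7 but-3-yn-2-one
Product: 8 N-{[(2S,4aS)-3-acetyl-2,4a,5,6,7,8-hexahydronaphthalen-2-yl]carbonyl}-(2R)-bornane-10,2-sultam (numbering of 19: H-9a and H-4a β; acyl group α; C3a=C4 and C8a=C9)
Conditions: 7 (3 equiv), BHT (cat.), PhMe, sealed tube, 115 °C, Ar; recrystallisation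
Reagents that add atoms: none
Why: Thermal Diels–Alder reaction; the acyl group on C9a and the alkyl group on C8a both raise the HOMO coefficient at C4a, which should bond to the unsubstituted alkyne carbon C4 ("ortho" adduct). Suprafacial addition places H-9a and H-4a cis, and the sultam shields the Cα-Si face so that the alkyne adds to the Re face and fixes C4a, the stereocentre from which all others are relayed. Crystallisation of the sultam derivative should remove the minor diastereomer.

Step 4
Reactants: 8 acetyl diene N-acyl sultam; 9 2-ethynyl-6-methylpyridine
Product: 12 tetracyclic lactone with 11-(6-methylpyridin-2-yl) and C10=C11 and C8a=C9 double bonds (H-3a H-4 H-9a and 3-CH3 α; H-4a β), via 9a-α-acyl hydroxy imide 10 (not isolated), via 9a-β-acyl hydroxy imide 11 (not isolated)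
Conditions: CoI2(dppe) (15 mol %), Zn, ZnI2 (30 mol %), H2O (2 equiv), MeCN–THF, 50 °C, 9 by syringe pump; then DBU, rt
Reagents that add atoms: none
Why: Proposed new method: zinc reduces Co(II) to a Co(I)–dppe species that binds 9 and the s-cis enone of 8 and couples them oxidatively, so that two carbons of like (electrophilic) polarity, C10 of the alkyne and the enone β-carbon C4, are joined while cobalt stays on the pyridyl-bearing carbon C11 and on the enolate. Water protonates the enolate at C3a and frees the methyl ketone; the alkenyl–cobalt bond, which syn-carbometallation has placed cis to C4, then adds to the ZnI2-activated C3=O (5-exo-trig closure of ring C) to give 10, and after DBU has epimerised the acidic, doubly allylic C9a (10 to 11) the tertiary alkoxide attacks C1 and expels the sultam (5-exo-trig closure of ring D). The closest known reaction types are the cobalt-catalysed reductive [3+2] cycloaddition of internal alkynes with cyclic enones and the nickel(0)-promoted [3+2] cyclisation of tethered alkynyl enones; an exocyclic methyl ketone, a terminal 2-pyridylalkyne and a terminating lactonisation have not been shown. C4: the flat 1,4-cyclohexadiene of 8 carries the bulky acyl sultam (on C9a) and C5 (on C4a) on its α face and only H-9a and H-4a on its β face, so metal and alkyne should arrive from β and H-4 ends α. C3a: protonation occurs anti to the metal, and only the cis arrangement (acetyl β) lets the tethered alkenyl metal reach the carbonyl group, while a trans epimer can re-enolise. C3: in the closure the methyl group should turn toward H-3a on the convex side and the metal-bound oxygen toward C9a, and only this epimer can lactonise, which also simplifies purification. Regioselectivity in the alkyne (C–C bond at the unhindered CH terminus, metal α to the electron-poor hetaryl group) is needed and is supported by the 6-methyl group, which weakens the N-coordination that could steer the metal to C10 or poison it. Chemoselectivity over alkyne cyclotrimerisation is sought by keeping the stationary concentration of 9 low.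

Step 5
Reactants: 12 tetracyclic diene lactone
Product: 14 8aα-hydroxy-C9=C9a-unsaturated lactone with the C10=C11 double bond and the pyridine retained, via allylic hydroperoxide 13 (not isolated)
Conditions: O2, hν (visible), tetraphenylporphyrin (cat.), CH2Cl2, −20 °C; then PPh3
Reagents that add atoms: dioxygen, O=O
Why: Schenck ene reaction followed by reduction of the hydroperoxide. Singlet oxygen should attack the electron-richer trialkyl alkene C8a=C9 from the convex α face, where the aligned allylic hydrogen on the more substituted side is H-9a, so oxygen is delivered suprafacially to C8a (α, trans to H-4a) and the double bond moves into conjugation. The hetaryl- and acyloxy-deactivated C10=C11 bond should react more slowly.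

Step 6
Reactants: 14 hydroxy dienyl lactone
Product: 15 saturated amino lactone with (2′S,6′S)-6′-methylpiperidin-2′-yl β on C11 (H-11 and H-9a α; 8a-OH α)
Conditions: H2 (5 bar), PtO2 (cat.), AcOH, rt; basic work-up
Reagents that add atoms: none
Why: Heterogeneous hydrogenation; the bowl adsorbs by its convex face, so H2 should add to C10=C11 and C9=C9a from α, which pushes the hetaryl group to the concave face and sets C11. In acid an N–H···O2 contact should hold the pyridinium nitrogen syn to O2, so the ring face turned toward H-11 is exposed while the other is covered by C10, and all-cis delivery gives the cis piperidine with 2′S,6′S. Platinum rather than palladium limits hydrogenolysis of the allylic C–O bonds.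

Step 7
Reactants: 15 amino lactone
Product: 16 N-acetyl derivative of 15
Conditions: Ac2O, pyridine, 40 °C
Reagents that add atoms: acetic anhydride, CC(=O)OC(C)=O
Why: Acylation of the secondary amine; the tertiary 8a-alcohol should not be acylated without a nucleophilic catalyst.

Step 8
Reactants: 16 N-acetyl saturated hydroxy lactone
Product: 19 target (3R,3aS,4S,4aS,8aS,11R,2′S,6′S), via selenide 17 (not isolated), via selenoxide 18 (not isolated)
Conditions: KHMDS (2.2 equiv), THF, −78 °C; PhSeBr; then H2O2, CH2Cl2–pyridine, 0 °C to rt
Reagents that add atoms: none
Why: α-Selenenylation of the lactone enolate and selenoxide syn-elimination. KHMDS (first equivalent consumed by the 8a-OH) is basic enough for the lactone but not for the N,N-dialkylacetamide. Selenium enters from the α face and finds a syn hydrogen on C9, whereas elimination toward C3a would flatten the carbon shared by three rings.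

## Compound list

1 | cyclohex-1-ene-1-carbaldehyde | O=CC1=CCCCC1 | starting material
2 | malonic acid | OC(=O)CC(=O)O | starting material
3 | (2E)-3-(cyclohex-1-en-1-yl)prop-2-enoic acid | OC(=O)/C=C/C1=CCCCC1 | intermediate
4 | (2R)-bornane-10,2-sultam, (3aS,6R,7aR) | CC1(C)[C@@H]2CC[C@]13CS(=O)(=O)N[C@@H]3C2 | starting material
5 | mixed anhydride of 3 and pivalic acid | CC(C)(C)C(=O)OC(=O)/C=C/C1=CCCCC1 | intermediate
6 | N-dienoyl sultam | CC1(C)[C@@H]2CC[C@]13CS(=O)(=O)N(C(=O)/C=C/C4=CCCCC4)[C@@H]3C2 | intermediate
7 | but-3-yn-2-one | CC(=O)C#C | starting material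
8 | (2S,4aS)-3-acetylhexahydronaphthalene-2-carbonyl sultam | CC1(C)[C@@H]2CC[C@]13CS(=O)(=O)N(C(=O)[C@H]4C=C5CCCC[C@H]5C=C4C(C)=O)[C@@H]3C2 | intermediate
9 | 2-ethynyl-6-methylpyridine | Cc1cccc(n1)C#C | starting material
10 | cyclopentenol, acyl sultam α on C9a | CC1(C)[C@@H]2CC[C@]13CS(=O)(=O)N(C(=O)[C@H]4C=C5CCCC[C@H]5[C@@H]5C=C(c6cccc(C)n6)[C@](C)(O)[C@H]45)[C@@H]3C2 | intermediate
11 | C9a epimer of 10, acyl sultam β | CC1(C)[C@@H]2CC[C@]13CS(=O)(=O)N(C(=O)[C@@H]4C=C5CCCC[C@H]5[C@@H]5C=C(c6cccc(C)n6)[C@](C)(O)[C@H]45)[C@@H]3C2 | intermediate
12 | tetracyclic pyridyl diene lactone | Cc1cccc(n1)C1=C[C@@H]2[C@H]3[C@@H](C=C4CCCC[C@@H]24)C(=O)O[C@@]13C | intermediate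
13 | 8aα-hydroperoxide | Cc1cccc(n1)C1=C[C@@H]2[C@H]3C(=C[C@]4(OO)CCCC[C@@H]24)C(=O)O[C@@]13C | intermediate
14 | 8aα-hydroxy enoate, C10=C11 retained | Cc1cccc(n1)C1=C[C@@H]2[C@H]3C(=C[C@]4(O)CCCC[C@@H]24)C(=O)O[C@@]13C | intermediate
15 | saturated amino hydroxy lactone | N1[C@@H](C)CCC[C@H]1[C@H]1C[C@@H]2[C@H]3[C@@H](C[C@]4(O)CCCC[C@@H]24)C(=O)O[C@@]13C | intermediate
16 | N-acetyl saturated hydroxy lactone | CC(=O)N1[C@@H](C)CCC[C@H]1[C@H]1C[C@@H]2[C@H]3[C@@H](C[C@]4(O)CCCC[C@@H]24)C(=O)O[C@@]13C | intermediate
17 | 9aα-phenylselanyl lactone | CC(=O)N1[C@@H](C)CCC[C@H]1[C@H]1C[C@@H]2[C@H]3[C@@]([Se]c5ccccc5)(C[C@]4(O)CCCC[C@@H]24)C(=O)O[C@@]13C | intermediate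
18 | selenoxide of 17 | CC(=O)N1[C@@H](C)CCC[C@H]1[C@H]1C[C@@H]2[C@H]3[C@@]([Se](=O)c5ccccc5)(C[C@]4(O)CCCC[C@@H]24)C(=O)O[C@@]13C | intermediate
19 | target CNP0529632.1 | CC(=O)N1[C@@H](C)CCC[C@H]1[C@H]1C[C@@H]2[C@H]3C(=C[C@]4(O)CCCC[C@@H]24)C(=O)O[C@@]13C | target

Total step count: 8. Longest linear sequence: 8 (1 to 19).

## Least certain steps

**Step 4 (key step).**
- What may go wrong:
  - cyclotrimerisation or oligomerisation of the terminal alkyne on low-valent cobalt
  - sequestration of the catalyst by the pyridine nitrogen
  - protonolysis of the alkenyl–metal bond before it adds to the ketone (open-chain reductive coupling only)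
  - reversed orientation of the alkyne
  - base-induced migration of the ring B double bonds before lactonisation
- Fallback (known chemistry), from 8 back to 12. Copper-catalysed 1,4-addition of vinylmagnesium bromide (CuBr·SMe2, TMSCl) from the β face gives the 4β-vinyl methyl ketone F1. Separately, 9 is hydrostannylated at its internal carbon (Bu3SnH, molybdenum isonitrile catalyst) to 2-methyl-6-[1-(tributylstannyl)ethenyl]pyridine F2. Tin–lithium exchange and CeCl3 turn F2 into the 1-pyridylvinyl nucleophile, which adds to the ketone of F1, and DBU then closes the lactone to the seco-diene lactone F3. Ring-closing metathesis (second-generation ruthenium benzylidene catalyst, TsOH to mask the pyridine) forms C10=C11 and gives 12.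

**Step 3.**
- What may go wrong:
  - slow cycloaddition of an acceptor-substituted diene at a temperature where 7 polymerises
  - erosion of facial selectivity at 115 °C
  - partial loss of regiocontrol, because the alkyl group on C4a opposes the other two directing effects
  - aromatisation of ring B by adventitious oxygen
- Fallback, from 3 and 7 back to 8: the sultam is used as a resolving handle instead of a controller. The less electron-poor free acid 3 is cycloadded thermally to the racemic keto acid F4. F4 is coupled to 4 as in step 2, and 8 is separated by crystallisation from its (2R,4aR)-diastereomer F5.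

**Step 6.**
- What may go wrong:
  - poor facial selectivity in the reduction of the pyridinium ring, because rotation about C11–C2′ presents both faces
  - hydrogenolysis of an allylic C–O bond before the neighbouring alkene is saturated
  - incomplete saturation of C9=C9a, which is harmless because material that keeps this bond becomes 19 directly in step 7
- Fallback, from 14 back to 15: the rotamer is locked by a stronger hydrogen bond in the ring-opened series. Saponification (LiOH) gives the hydroxy acid F6, whose free 3-OH donates a six-membered O–H···N hydrogen bond to the neutral pyridine and holds nitrogen syn to oxygen. Hydrogenation over Rh/Al2O3 in neutral ethanol gives the amino hydroxy acid F7, and acidification relactonises it to 15.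

**Step 5.**
- What may go wrong:
  - hydrogen abstraction from C8 with oxygen delivered to C9
  - a competing ene reaction at C10=C11
  - photo-oxidative degradation
- Fallback, from 12 back to 14, by a Mislow–Evans sequence. KHMDS and PhSSPh give the 9aα-phenylsulfanyl lactone F8. One equivalent of mCPBA on the trifluoroacetate salt (pyridine masked) gives the sulfoxide F9, which rearranges suprafacially ([2,3]) to the 8aα-sulfenate F10. Diethylamine cleaves F10 to 14.

**Step 8.**
- What may go wrong:
  - competing deprotonation and selenenylation at the acetamide methyl group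
  - slow enolisation of the hindered C9a–H
  - elimination in the wrong direction
- Fallback, from 16 directly to 19: allyl-palladium-catalysed dehydrogenation of the zinc enolate (Zn(TMP)2, [Pd(allyl)Cl]2 cat., allyl pivalate). The alkene arises by β-hydride elimination, and an acetamide enolate, which has no β-hydrogen, is simply reprotonated. This fallback makes no new compound (F0).

## Further compounds

F1 | step 4 | 4β-vinyl methyl ketone, 1,4-adduct of 8 | CC1(C)[C@@H]2CC[C@]13CS(=O)(=O)N(C(=O)[C@H]4C=C5CCCC[C@H]5[C@H](C=C)[C@@H]4C(C)=O)[C@@H]3C2
F2 | step 4 | 2-methyl-6-[1-(tributylstannyl)ethenyl]pyridine | C=C([Sn](CCCC)(CCCC)CCCC)c1cccc(C)n1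
F3 | step 4 | seco-diene lactone (4β-vinyl, 3-[1-(6-methylpyridin-2-yl)ethenyl]) | C=C[C@@H]1[C@H]2[C@@H](C=C3CCCC[C@@H]13)C(=O)O[C@@]2(C)C(=C)c1cccc(C)n1
F4 | step 3 | rac-(2S*,4aS*)-3-acetyl-2,4a,5,6,7,8-hexahydronaphthalene-2-carboxylic acid (one enantiomer drawn) | OC(=O)[C@H]1C=C2CCCC[C@H]2C=C1C(C)=O
F5 | step 3 | (2R,4aR)-diastereomer of 8 | CC1(C)[C@@H]2CC[C@]13CS(=O)(=O)N(C(=O)[C@@H]4C=C5CCCC[C@@H]5C=C4C(C)=O)[C@@H]3C2
F6 | step 6 | hydroxy acid from ring opening of 14 | Cc1cccc(n1)C1=C[C@@H]2[C@@H](C(=C[C@]3(O)CCCC[C@@H]23)C(=O)O)[C@@]1(C)O
F7 | step 6 | saturated amino hydroxy acid | N1[C@@H](C)CCC[C@H]1[C@H]1C[C@@H]2[C@@H]([C@@H](C[C@]3(O)CCCC[C@@H]23)C(=O)O)[C@@]1(C)O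
F8 | step 5 | 9aα-phenylsulfanyl derivative of 12 | Cc1cccc(n1)C1=C[C@@H]2[C@H]3[C@@](Sc5ccccc5)(C=C4CCCC[C@@H]24)C(=O)O[C@@]13C
F9 | step 5 | sulfoxide of F8 | Cc1cccc(n1)C1=C[C@@H]2[C@H]3[C@@](S(=O)c5ccccc5)(C=C4CCCC[C@@H]24)C(=O)O[C@@]13C
F10 | step 5 | 8aα-benzenesulfenate | Cc1cccc(n1)C1=C[C@@H]2[C@H]3C(=C[C@]4(OSc5ccccc5)CCCC[C@@H]24)C(=O)O[C@@]13C
F0 | step 8 | none | none
A1 | alternative 1 | tertiary cyclopentenyl (E)-3-(cyclohexenyl)acrylate carrying the pyridine on C11 | Cc1cccc(n1)[C@H]1CC=C[C@@]1(C)OC(=O)/C=C/C1=CCCCC1
A2 | alternative 1 | tetracyclic lactone with 11β-pyridyl and C8a=C9 | Cc1cccc(n1)[C@H]1C[C@@H]2[C@H]3[C@@H](C=C4CCCC[C@@H]24)C(=O)O[C@@]13C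
A3 | alternative 2 | tricyclic diene acid (C3=C11, C8a=C9) | OC(=O)[C@@H]1C=C2CCCC[C@H]2[C@@H]2CC=C(C)[C@H]12
A4 | alternative 2 | 11α-iodolactone | I[C@@H]1C[C@@H]2[C@H]3[C@@H](C=C4CCCC[C@@H]24)C(=O)O[C@@]13C
A5 | alternative 2 | 2-bromo-6-methylpyridine | Cc1cccc(Br)n1
A6 | alternative 3 | (S)-6-methyl-2,3,4,5-tetrahydropyridine 1-oxide | C[C@H]1CCCC=[N+]1[O-]
A7 | alternative 3 | isoxazolidine cycloadduct with the target configuration | C[C@H]1CCC[C@@H]2N1O[C@@]1(C)[C@@H]2C[C@@H]2[C@H]1[C@H](C(=O)O)C=C1CCCC[C@@H]21
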